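**Assumptions.** (−)-Linalool is taken as the commercial natural (R)-enantiomer of high ee. Dictyol numbering is used throughout: C1/C5 are the ring-fusion carbons, C4 is the ring alkene carbon bearing CH3, C6 is the carbinol, C7 bears the side chain, C10 bears the exocyclic CH2, C11 is the quaternary THF carbon, C14 is the THF CH, and C15 is CMe2OAc.

## Retrosynthetic overview
1. The target ⇐ β,γ-enone 13 (hydride to C6 from the convex face) ⇐ conjugated enone 12 (deconjugative protonation sets C5).
2. The seven-membered ring closes last, at C8–C9. A visible-light 7-endo allyl-radical cyclisation onto an α-methylene ketone sets C7 and regenerates C10=CH2.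
3. C6–C7 is formed by Nozaki–Hiyama–Kishi union of a C10 enal with a C12 vinyl triflate. The skeleton is limonene plus linalool.
4. The cyclopentene comes from (R)-limonene by ring cleavage and aldol, which supplies C1. The THF comes from (R)-linalool as furanoid linalool oxide, which supplies C11 and then C14.
5. Ring order: cyclopentene and THF are made on separate branches, then the cycloheptane.

## Route

**Step 1**
Reactants: 1, (R)-(+)-limonene
Product: 2, (3R)-6-oxo-3-(prop-1-en-2-yl)heptanal
Conditions: O3 (1.0 equiv, indicator-controlled), CH2Cl2/MeOH, −78 °C; then Me2S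
Reagents that add atoms: ozone, [O-][O+]=O
Why: In this chemoselective ozonolysis, electrophilic ozone cleaves the trisubstituted ring alkene faster than the 1,1-disubstituted isopropenyl group, and the purchased stereocentre (future C1) is untouched.

**Step 2**
Reactants: 2
Product: 3, (5S)-2-methyl-5-(prop-1-en-2-yl)cyclopent-1-ene-1-carbaldehyde
Conditions: piperidine (cat.), AcOH (cat.), toluene, reflux (−H2O)
Reagents that add atoms: none
Why: This is an enamine-mediated intramolecular aldol condensation in which the aldehyde α-carbon attacks the methyl ketone (five-membered ring only), and the S descriptor reflects a CIP priority change, not a change in geometry.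

**Step 3**
Reactants: 4, (R)-(−)-linalool
Product: 5, trans-furanoid linalool oxide, 2-[(2R,5R)-5-ethenyl-5-methyloxolan-2-yl]propan-2-ol, carried on together with its C14 epimer and about 20% pyranoid isomers
Conditions: mCPBA, CH2Cl2, 0 °C; then p-TsOH (cat.), rt
Reagents that add atoms: mCPBA, OOC(=O)c1cccc(Cl)c1
Why: Prilezhaev epoxidation of the more nucleophilic trisubstituted alkene is followed by 5-exo epoxide opening by the C11 hydroxyl, with C11 bought in; methyl and vinyl give almost no 1,4-induction (trans:cis about 1:1), so C14 is secured as a separable diastereomer relative to C11 in step 4.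

**Step 4**
Reactants: 5 (mixture)
Product: 6, 2-[(2R,5R)-5-ethenyl-5-methyloxolan-2-yl]propan-2-yl acetate, single isomer
Conditions: Ac2O, NaOAc, reflux; silica gel chromatography
Reagents that add atoms: acetic anhydride, CC(=O)OC(C)=O
Why: Forcing acetylation installs the tertiary acetate of the target before any secondary alcohol exists, and the cis and trans acetates (unlike the alcohols) separate cleanly.

**Step 5**
Reactants: 6
Product: 7, 2-[(2R,5R)-5-acetyl-5-methyloxolan-2-yl]propan-2-yl acetate
Conditions: Pd(quinox)Cl2 (5 mol %), AgSbF6, aq. TBHP, CH2Cl2, rt
Reagents that add atoms: tert-butyl hydroperoxide, CC(C)(C)OO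
Why: This peroxide-mediated Wacker-type oxidation is catalyst-controlled and Markovnikov-selective, so it gives the methyl ketone even with an allylic ether oxygen, and no stereocentre is involved.

**Step 6**
Reactants: 7
Product: 8, 1-[(2R,5R)-5-(2-acetoxypropan-2-yl)-2-methyloxolan-2-yl]ethenyl trifluoromethanesulfonate
Conditions: KHMDS (1.05 equiv), THF, −78 °C; PhNTf2
Reagents that add atoms: N-phenylbis(trifluoromethanesulfonimide), O=S(=O)(N(c1ccccc1)S(=O)(=O)C(F)(F)F)C(F)(F)F
Why: In this enol triflation the ketone can enolise only toward CH3 because C11 is quaternary, and it is far more acidic than the acetate, so a single 1,1-disubstituted vinyl triflate forms.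

**Step 7**
Reactants: 8 and 3
Product: 9, the bis-allylic alcohol CH2=C7(C11-THF)–C6H(OH)–(2-methyl-5-isopropenylcyclopent-1-enyl), with (1S,11R,14R) configuration and C6 as an epimer mixture
Conditions: CrCl2 (5 equiv), NiCl2 (2 mol %), DMF, rt
Reagents that add atoms: none
Why: In the Nozaki–Hiyama–Kishi coupling the alkenylchromium adds 1,2 to the hindered enal and tolerates the ester and ether, and the C6 epimers do not matter because C6 is oxidised next.

**Step 8**
Reactants: 9
Product: 10, cross-conjugated dienone (C4=C5–C6(=O)–C7=C8H2), (1S,11R,14R)
Conditions: Dess–Martin periodinane, NaHCO3, CH2Cl2, 0 °C to rt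
Reagents that add atoms: none
Why: Buffered Dess–Martin oxidation of the doubly allylic alcohol is non-acidic and so avoids Nazarov closure of the divinyl ketone.

**Step 9**
Reactants: 10
Product: 11, allylic chloride in which the C1 substituent is now C10(=CH2)CH2Cl; (1R,11R,14R), where the C1 descriptor change is due to CIP priority only
Conditions: aq. NaOCl, CeCl3·7H2O, CH2Cl2/H2O, 0 °C
Reagents that add atoms: sodium hypochlorite, [Na+].[O-]Cl
Why: Ene-type electrophilic allylic chlorination by HOCl hits the isopropenyl group because it is the only electron-rich alkene left, both enone alkenes being deactivated as in the 10-chlorination of carvone.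

**Step 10 (key step)**
Reactants: 11
Product: 12, hydroazulenone (C4=C5 conjugated with the C6 ketone, C10=CH2, H7 cis to H1), (1S,7S,11R,14R)
Conditions: 4CzIPN (5 mol %), i-Pr2NEt (3 equiv), NaI (1 equiv), H2O (10 equiv), MeCN (5 mM), 450 nm LEDs, rt; brief DBU equilibration if needed
Reagents that add atoms: none
Why: Proposed new method: a visible-light halogen-atom-transfer 7-endo-trig Giese cyclisation of a stabilised 2-substituted allyl radical, in which in-situ Finkelstein exchange gives the allyl iodide, reductive quenching of 4CzIPN* by the amine gives an α-aminoalkyl radical that abstracts iodine, and the resulting allyl radical (equivalent CH2 termini, so either one gives the same skeleton and restores C10=CH2) attacks the unhindered C8 terminus of the s-trans α-methylene ketone from below the enone plane; 6-exo attack at C7 is blocked by quaternary C11, 5-endo attack at C4 is disfavoured, and addition to C=O is reversible; the tertiary α-keto radical (about −0.6 V) is reduced by 4CzIPN•− (−1.2 V) while the allyl radical (about −1.4 V) is not, so no allyl anion forms and 1,2-addition to C6 is avoided; the enolate is protonated on the open face syn to H1 because the C8–C10 bridge lies on the other face, and this also places the bulky C11 group pseudo-equatorial, so kinetic and thermodynamic control agree at C7; the closest known reaction types are photoredox/XAT Giese additions of unstabilised alkyl iodides and tin-hydride 7-endo cyclisations onto acryloyl acceptors.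

**Step 11**
Reactants: 12
Product: 13, cis-fused β,γ-enone (C3=C4, H5 cis to H1 and H7), (1R,5R,7S,11R,14R), used crude
Conditions: LDA (2.5 equiv), THF/DMPU, −78 °C; inverse quench into AcOH/THF, −78 °C
Reagents that add atoms: none
Why: In this deconjugative protonation, γ-deprotonation at C3 gives the through-conjugated endocyclic dienolate (as with 2-methylcycloalkenyl carbonyls), kinetic α-protonation at C5 occurs from the convex face syn to H1, and the excess base only converts the acetate temporarily to its lithium enolate.

**Step 12**
Reactants: 13
Product: 14, target, (1R,5R,6S,7R,11R,14R)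
Conditions: NaBH4, CeCl3·7H2O, MeOH/THF, −40 to −20 °C
Reagents that add atoms: none
Why: Luche reduction is fast and non-basic, so there is no reconjugation and the acetate is untouched, and hydride arrives from the convex face carrying H1, H5 and H7, which places the C6 hydroxyl cis to the C7 side chain (6S).

## Compound list
1 | (R)-(+)-limonene | CC1=CC[C@@H](CC1)C(C)=C | starting material
2 | (3R)-6-oxo-3-(prop-1-en-2-yl)heptanal | CC(=O)CC[C@H](CC=O)C(C)=C | intermediate
3 | (5S)-2-methyl-5-(prop-1-en-2-yl)cyclopent-1-ene-1-carbaldehyde | O=CC1=C(C)CC[C@H]1C(C)=C | intermediate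
4 | (R)-(−)-linalool | C=C[C@@](O)(C)CCC=C(C)C | starting material
5 | (2R,5R)-trans-furanoid linalool oxide | C=C[C@@]1(C)CC[C@H](C(C)(C)O)O1 | intermediate
6 | (2R,5R)-trans-linalool oxide acetate | C=C[C@@]1(C)CC[C@H](C(C)(C)OC(C)=O)O1 | intermediate
7 | 2-[(2R,5R)-5-acetyl-5-methyloxolan-2-yl]propan-2-yl acetate | CC(=O)[C@@]1(C)CC[C@H](C(C)(C)OC(C)=O)O1 | intermediate
8 | vinyl triflate of 7 | C=C(OS(=O)(=O)C(F)(F)F)[C@@]1(C)CC[C@H](C(C)(C)OC(C)=O)O1 | intermediate
9 | bis-allylic alcohol (C6 epimers) | C=C(C(O)C1=C(C)CC[C@H]1C(C)=C)[C@@]1(C)CC[C@H](C(C)(C)OC(C)=O)O1 | intermediate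
10 | cross-conjugated dienone | C=C(C(=O)C1=C(C)CC[C@H]1C(C)=C)[C@@]1(C)CC[C@H](C(C)(C)OC(C)=O)O1 | intermediate
11 | allylic chloride dienone | C=C(C(=O)C1=C(C)CC[C@H]1C(=C)CCl)[C@@]1(C)CC[C@H](C(C)(C)OC(C)=O)O1 | intermediate
12 | conjugated hydroazulenone | C=C1CC[C@@H]([C@@]2(C)CC[C@H](C(C)(C)OC(C)=O)O2)C(=O)C2=C(C)CC[C@@H]12 | intermediate
13 | cis-fused β,γ-enone | C=C1CC[C@@H]([C@@]2(C)CC[C@H](C(C)(C)OC(C)=O)O2)C(=O)[C@H]2C(C)=CC[C@@H]12 | intermediate
14 | target | C=C1CC[C@@H]([C@@]2(C)CC[C@H](C(C)(C)OC(C)=O)O2)[C@@H](O)[C@H]2C(C)=CC[C@@H]12 | target

## Summary
Total steps: 12.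
Longest linear sequence: 10 (steps 3–12, from linalool).

Steps most likely to fail:
1. **Step 10 (new allyl-radical 7-endo closure).** The stabilised radical may add too slowly, be reduced, or dimerise.
   Fallback (known polar chemistry): convert the allyl chloride to the allyltrimethylsilane by Pd-catalysed silylation with Me3SiSiMe3, or carry the silane from limonene metalated at C10 and quenched with TMSCl. Then close the ring by a fluoride- or EtAlCl2-induced intramolecular Hosomi–Sakurai conjugate allylation.
2. **Step 5 (Wacker oxidation of a vinyl group on a quaternary, oxygenated carbon).** It may be slow or give aldehyde.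
   Fallback: bypass 7 and 8. Ozonolyse 6 to the aldehyde, homologate with the Ohira–Bestmann reagent to the terminal alkyne, then couple with 3 by Ni(0)/bulky-NHC/silane reductive coupling (branched-selective) to give silyl-protected 9.
3. **Step 11 (deconjugation).** Risks are the wrong dienolate (exocyclic C4=CH2), reconjugation, or acetate loss.
   Fallback: form the cyclopentene last. Take keto-aldehyde 2 through steps 7–10, using the aldehyde selectivity of the NHK coupling. Then close C4–C5 by intramolecular aldol addition of the cycloheptanone. Finally dehydrate the tertiary alcohol away from the carbonyl with Burgess reagent (syn-elimination) to give 13 directly.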